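The numbers in the tables stem from a simulated flask on assumed constants; noise was put on by code.

Start from the red run. You ask for a quick number for the flask, the blue recipe followed to 15 min, and you suspect that the exchange is weak.

in all of them: left-handed substrate 0.075 M; right-handed substrate 0.075 M; free catalyst 0.15 mM
- blue: partner 0.30 M; racemization catalyst 3.8 mM; the very flask that is asked about, followed so far
- red: partner 0.30 M; racemization catalyst 7.6 mM; run made earlier
- flask: partner 0.300 M; racemization catalyst 3.8 mM; time 15 min

blue run (percent of the left-handed substrate and right-handed substrate together charged)

| time / s | left-handed product / % | right-handed product / % |
|---|---|---|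
| 10.0 | 0 | 0 |
| 20.0 | 1.5 | 0.6 |
| 40.0 | 3.8 | 1.2 |
| 80.0 | 5.0 | 2.5 |

red run (percent of the left-handed substrate and right-handed substrate together charged)

| time / min | left-handed product / % | right-handed product / % |
|---|---|---|
| 1.00 | 3.8 | 1.5 |
| 2.50 | 9.1 | 3.2 |
| 5.00 | 12.7 | 2.9 |
| 8.00 | 19.1 | 6.3 |
| 10.0 | 21.7 | 8.9 |

(readings scatter by 1 percentage point)

- left-handed product and right-handed product together, in percent of the left-handed substrate and right-handed substrate charged together, at 15 min
- excess of left-handed product over right-handed product in the product at 15 min
- whether the exchange between left-handed substrate and right-handed substrate keeps pace with the reaction: how far the product's excess at 15 min gets from its value without exchange to its value with instant exchange (above 80% keeps pace, below 20% hardly takes part, else lags behind)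

- free catalyst is single-handed; left-handed substrate and right-handed substrate are mirror images of each other, charged as a racemate, each of them at the stated concentration
- an excess is the difference of the two amounts in percent of their sum
- an excess is below zero if the other one leads

Blue shows 7.50% of product at 80.0 s and red 5.30% at 1.00 min, so I can read no effect of the doubled racemization catalyst on the rate, and I borrow red's longer course for blue. I treat the loss of substrate as pseudo-first-order and take red's last reading, 30.6% at 10.0 min. That gives 19.0 min as the reaction half-life, the time in which half of the two substrates together reacts. The asked time holds 0.789 of these, so I commit to 42.2% of product.

The same half-life is my yardstick for the exchange: in this flask it keeps pace if the excess between the two substrates decays with a half-time well under 19.0 min. Red's product excess at 10.0 min reads 41.8%, but each reading scatters by 1 percentage point, and I can draw no such half-time from it, so I give no excess of my own.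

The forecast does commit: 41% (35% to 47%), an excess of 40% (33% to 47%), and an exchange that lags behind, on the ground “so exchange is weak”.

The flask gives 38.5% with an excess of 46.7%, and the exchange keeps pace, at 94% of the way.

    partner + racemization catalyst → spent catalyst (k = 0.00560 /M/s)
    left-handed substrate + racemization catalyst ⇌ right-handed substrate + racemization catalyst, rate k2*[racemization catalyst]*[left-handed substrate] forward; the back reaction follows from the equilibrium constant (k = 9.60 /M/s)
    partner + free catalyst + left-handed substrate → free catalyst + left-handed product (k = 39.0 /M²/s)
    partner + free catalyst + right-handed substrate → free catalyst + right-handed product (k = 14.0 /M²/s)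
    free catalyst ⇌ dormant form (K = 1.20, k = 0.00580 /s)

At 15.0 min, with 26.5% of its charge of racemization catalyst remaining, a substrate excess has a half-time of 35.8 s by the exchange taken by itself, far shorter than 19.0 min, and among what is left of the two substrates the excess of right-handed substrate over left-handed substrate is 0.998%.

In the flask with 0.75 M of partner, taking the rate as proportional to [partner], the reaction half-life scales to 7.59 min, which predicts 74.6% of product, while the 3.30% of its charge of racemization catalyst left at 15.0 min gives an exchange half-time of 4.80 min, shorter than the reaction half-life but no longer far below it. That flask gives 70.6% with an excess of 44.5%, and left-handed substrate 13.0% against right-handed substrate 16.4%.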